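## Structural features

The target is a bicyclic ent-labdane: a trans-fused decalin in which ring A (C1–C5, C10) and ring B (C5–C10) share the C5–C10 bond, with a gem-dimethyl group on C4, an angular methyl (C20) on C10 and an exocyclic methylene (C8=C17) on ring B. C9 carries a two-carbon link (C11–C12) to a trisubstituted (13E)-alkene whose C14 end is a free carboxylic acid (C15) and whose C13 bears an acetoxymethyl group (C16). There are four stereocentres (2R,5R,9R,10R): C5, C10 and C9 are contiguous, and the C2 carbinol is 1,3 to the quaternary C10, with its equatorial oxygen cis to the C10–C9 bond and trans to C20. The fragile points are the primary allylic acetate (it has to survive beside a free acid and a free secondary alcohol, which rules out late hydrolysis), the 1,1-disubstituted alkene (it moves into the ring under acid) and the geometry of the β,β-disubstituted enoate. The real difficulty is the quaternary C10, placed between the C9 stereocentre and C5 with its neighbouring quaternary C4, and its correlation with the remote C2 carbinol in one enantiomer. The key step exploits the cis-1,3 relation of the C2–O bond and the C10–C9 bond on ring A: an acyl group on O2 can hold C11, C9, C8 and C17 over one face of a C10=C5–C6=C7 diene, so that C9 can bond to C10 only cis to O2. This relation runs between C2 and C10 across C1; C10 is one of its two ends, not the atom in the middle.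

## Logic of the disconnections

29 from 28. The only bond cut is the O–C bond of the carboxyl protecting group at C15. It comes last because the C16 acetate forbids hydrolytic unmasking of the acid; a fluoride-labile ester can leave while the acetate, both alkenes and the free C2 hydroxyl stay. The forward step must fragment the ester without acetate loss.

28 from 25. The C9–H bond is removed and C8=C17 is moved back into the ring as C8=C9 with a hydroxyl on C17. The C9 stereocentre and the exocyclic methylene thus become a tetrasubstituted alkene with an allylic alcohol, which is what an alkyne cycloaddition leaves behind. The forward step must deliver hydrogen to C9 on the face away from C20 and must act on the primary allylic hydroxyl only.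

25 from 24. The O–Si bond at O17 is cut. The forward desilylation must spare the silicon-containing ester at C15 and the acetate.

24 from 18 and 22. The C12–C13 bond (sp3–sp2) is cut. The C13–C16 unit, with alkene geometry, acetate and masked acid, becomes one small fragment, and the bicycle needs only a vinyl group at C11. The forward step needs hydroboration at the vinyl group alone and coupling with retention of the iodoalkene geometry.

22 from 12 (through 21 and 19). C–I and C–H are cut as the elements of HI across an alkyne, the acetate is traced to the silyl ether and the ester to 12, which is also the tether acid. Side chain and tether therefore come from one building block. The forward addition must be anti so that iodine ends cis to the ester.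

18 from 16 (through 17). C11=C12 is cut back to a C11 aldehyde and then to the C11 alcohol. The oxidation must touch only the allylic primary alcohol, and the olefination must tolerate a hindered aldehyde and a free hydroxyl.

16 from 15. The C5–H and C6–H bonds are cut, restoring C5=C6. This reduction has to follow the opening of the lactone: the bridged lactone holds C9 axial on ring A and can only accommodate a cis ring fusion. The forward step must add hydrogen from the face opposite C20 and leave C8=C9 and both allylic C–O bonds.

15 from 14. The C11–O2 lactone bond is cut by reduction. This frees the C2 hydroxyl and sets C11 at the alcohol level, while O17 stays silylated, so O11 and O17 are differentiated without a selective step.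

14 from 13. C9–C10 and C7–C8 are cut in the retro-[4+2] sense. Ring B and the lactone vanish together and the quaternary C10 becomes a trigonal diene terminus, leaving the C2 carbinol as the only stereocentre. The forward step must bring C9 to the tetrasubstituted C10 from the face of O2 and must outrun thermal isomerisation of the diene.

13 from 8 and 12. The acyl C11–O2 bond is cut. The forward esterification of a secondary alcohol with an ynoic acid must avoid conjugate addition.

12 from 9 (through 10 and 11). The C9–C11 bond is cut (carboxylation of an acetylide), then O–Si.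

8 from 5 and 6 (through 7). The C5–C6 bond between ring A and the vinyl group is cut, then O–Si at O2. The forward coupling takes place at a hindered, tetrasubstituted alkenyl triflate.

5 from 1 (through 4, 3 and 2). The triflate O–S bond and the β C–H bond are cut back to the enone, O–Si is cut, and the carbinol C–H bond is traced to the C4 carbonyl of 1. One catalytic reduction introduces the only stereocentre the route has to buy. The S descriptor of 4, 5, 7, 8 and 13 and the R descriptor of 2 and 3 describe the same spatial arrangement, because the ranking of the two ring branches changes when the alkene moves.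

## Other disconnections considered

Alternative 1: The cut is C3–C4 of ring A, opened up by first breaking the C4–C7 bond of a cyclobutane. (1S,5S)-Verbenone A1 supplies C5 and the gem-dimethyl carbon C4; conjugate allylation at C10 and alkylation at C9 would lead to the bicyclic ketone A2. In the forward key step formic acid would activate the C8 carbonyl of A2, the C4–C7 bond would break to a tertiary C4 cation and the C8 enol, the terminal alkene carbon C3 would close ring A onto C4, and formate would capture C2 to give the decalone A3.
- In favour: the chiral pool is cheap, C5 is bought, C10 is set by addition anti to the bridge of a rigid bicycle, and the trans fusion follows from that. A3 already carries C11–C12 at the ester level, which is better than the chosen plan, where C12 has to be added.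
- Against: C2 is created by capture of a secondary cation by an external nucleophile, so axial capture, elimination and hydride shift compete. A monosubstituted alkene is a weak terminator. The C8 ketone must later be methylenated next to an epimerisable C9.
- Comparison: on structure, control of C5 and C10 is the equal of the chosen plan, but control of C2 is weaker than a catalyst-controlled carbonyl reduction. On mechanism, it is a stepwise cationic process with open intermediates against a concerted cycloaddition. On step economy, it is equal or slightly better up to the decalin, and both plans still have to build C13–C16.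

Alternative 2: The cut is C8–C9 of ring B. (R)-α-Ionone A4 supplies C5, C4 and the C20-bearing carbon. Ring A would then need oxygen at C2 and a quaternary C10 carrying an (E)-enoate, and the side chain would be turned into an alkenyl triflate, to reach A5. In the forward key step zerovalent palladium (from Pd(OAc)2/PPh3) would insert into the C8–O bond of A5, the alkenylpalladium would add 6-exo to C9, and formate would reduce the C11 palladium enolate to give the ester A6.
- In favour: the exocyclic methylene, the C9 stereocentre and the C11–C12 ester arm arrive in one mild step. No transposition is needed, which is better than the chosen plan.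
- Against: the burden moves to A5. C10 must be made quaternary by conjugate addition to a β,β-disubstituted enone with facial control from C5 alone, and the C2 ketone must then be reduced diastereoselectively. Enantiopure A4 is less accessible than the racemate. The insertion is onto a carbon next to the quaternary C10, where direct reduction of the alkenylpalladium can compete.
- Comparison: on structure, ring B is closed around existing C5 and C10, whereas the chosen plan makes C10 in the ring-forming step under covalent control from C2. On mechanism, it is organometallic insertion and reduction against a pericyclic step. On step economy, it is better after its key step and worse before it, so roughly equal overall.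

Alternative 3: The cuts are C4–C5 and C9–C10 at once, so both rings come from the acyclic triene A7. In the forward key step Co(salen) with PhSiH3 and an N-fluoro-2,4,6-trimethylpyridinium salt would transfer a hydrogen atom to C18 of the 1,1-disubstituted C4=C18 alkene and oxidise the tertiary C4 radical to a cation equivalent. C5=C10 and then the allylsilane would add in a chair–chair array, and loss of silicon would release C8=C17 in the pivalate A8.
- In favour: two rings, two bonds and three stereocentres (C5, C9, C10) form in one step, which is better than the chosen key step, which sets one. The exocyclic methylene and the C11–C12 arm come directly, under mild, neutral conditions.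
- Against: the only control element is the C2 silyloxy group on the chain between initiator and first alkene. Its equatorial preference is a conformational bias, not a constraint. Hydrogen-atom transfer must select one of four alkenes, and interruption after the first ring or reduction of the radical can intervene. A7 needs two stereodefined trisubstituted alkenes and an enantiopure carbinol.
- Comparison: on structure, the whole decalin is built relative to C2, against C10 in the key step and C5 and C9 in later steps. On mechanism, it is a radical–polar crossover cation–olefin cascade against a concerted cycloaddition. On step economy, it is probably the shortest if the diastereoselectivity holds. The chosen plan is preferred because the C2-to-C10 relation is enforced by a covalent tether.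

Key step: step 9

Remark: atom numbers are those of the labdane skeleton (ring A = C1–C5, C10; ring B = C5–C10; C17 on C8; C18 and C19 on C4; C20 on C10; side chain C11–C16).
Remark: in step 1 the (R,R)-ligand is assumed to deliver the R carbinol, the alkene taking the place of the aryl group of an aryl ketone; if the sense is the reverse, the (S,S)-ligand is used with no other change.

## Steps

Step 1
Reactants: 1 ketoisophorone (2,6,6-trimethylcyclohex-2-ene-1,4-dione)
Product: 2 (R)-4-hydroxy-2,6,6-trimethylcyclohex-2-en-1-one
Conditions: RuCl(p-cymene)[(R,R)-TsDPEN] (cat.), i-PrOH, rt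
Reagents that add atoms: none
Why: Noyori-type asymmetric transfer hydrogenation; the unhindered conjugated C4 carbonyl is reduced while the C1 carbonyl, flanked by a quaternary carbon and a methyl-bearing alkene carbon, stays, and the ligand enantiomer fixes the carbinol (the future C2) as R.

Step 2
Reactants: 2 (R)-4-hydroxy-2,6,6-trimethylcyclohex-2-en-1-one
Product: 3 (R)-4-(tert-butyldimethylsilyloxy)-2,6,6-trimethylcyclohex-2-en-1-one
Conditions: TBSCl, imidazole, DMF, rt
Reagents that add atoms: tert-butyldimethylsilyl chloride, CC(C)(C)[Si](C)(C)Cl
Why: Standard silylation of a secondary allylic alcohol; the ether keeps the oxygen inert in the hydride and palladium steps that follow.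

Step 3
Reactants: 3 (R)-4-(tert-butyldimethylsilyloxy)-2,6,6-trimethylcyclohex-2-en-1-one
Product: 5 (S)-4-(tert-butyldimethylsilyloxy)-2,6,6-trimethylcyclohex-1-en-1-yl trifluoromethanesulfonate, via lithium enolate 4 (not isolated)
Conditions: LiBH(s-Bu)3, THF, −78 °C; then PhNTf2, −78 °C to rt
Reagents that add atoms: N-phenylbis(trifluoromethanesulfonimide), O=S(=O)(N(c1ccccc1)S(=O)(=O)C(F)(F)F)C(F)(F)F
Why: Conjugate reduction of a β-unsubstituted cyclohexenone by a hindered borohydride followed by O-triflation of the enolate; the gem-dimethyl group shields the carbonyl against 1,2-addition, only one enolate regioisomer can form, and the carbinol centre is not touched.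

Step 4
Reactants: 5 (S)-4-(tert-butyldimethylsilyloxy)-2,6,6-trimethylcyclohex-1-en-1-yl trifluoromethanesulfonate; 6 tributyl(vinyl)stannane
Product: 7 (S)-tert-butyldimethyl[(3,5,5-trimethyl-4-vinylcyclohex-3-en-1-yl)oxy]silane
Conditions: Pd(PPh3)4 (cat.), LiCl, THF, reflux
Reagents that add atoms: none
Why: Stille coupling of an alkenyl triflate with a vinylstannane, with chloride to turn over the triflate-derived palladium intermediate; the reaction type is established for 2,6,6-trimethylcyclohexenyl triflates.

Step 5
Reactants: 7 (S)-tert-butyldimethyl[(3,5,5-trimethyl-4-vinylcyclohex-3-en-1-yl)oxy]silane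
Product: 8 (S)-3,5,5-trimethyl-4-vinylcyclohex-3-en-1-ol
Conditions: Bu4NF, THF, rt
Reagents that add atoms: none
Why: Fluoride cleavage of a secondary silyl ether; the diene and the stereocentre are unaffected.

Step 6
Reactants: 9 propargyl alcohol
Product: 10 tert-butyldimethyl(prop-2-yn-1-yloxy)silane
Conditions: TBSCl, imidazole, CH2Cl2, rt
Reagents that add atoms: tert-butyldimethylsilyl chloride, CC(C)(C)[Si](C)(C)Cl
Why: Standard silylation of a primary alcohol, which allows clean C-lithiation in the next step.

Step 7
Reactants: 10 tert-butyldimethyl(prop-2-yn-1-yloxy)silane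
Product: 12 4-(tert-butyldimethylsilyloxy)but-2-ynoic acid, via lithium acetylide 11 (not isolated)
Conditions: n-BuLi, THF, −78 °C; CO2; then dilute HCl to pH 3
Reagents that add atoms: carbon dioxide, O=C=O
Why: Deprotonation of a terminal alkyne and carboxylation of the acetylide; brief mild acidification keeps the primary silyl ether.

Step 8
Reactants: 8 (S)-3,5,5-trimethyl-4-vinylcyclohex-3-en-1-ol; 12 4-(tert-butyldimethylsilyloxy)but-2-ynoic acid
Product: 13 (S)-3,5,5-trimethyl-4-vinylcyclohex-3-en-1-yl 4-(tert-butyldimethylsilyloxy)but-2-ynoate
Conditions: DCC, DMAP (cat.), CH2Cl2, 0 °C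
Reagents that add atoms: none
Why: Steglich esterification; acylation at oxygen retains the carbinol configuration, and low temperature with only catalytic DMAP limits conjugate addition to the ynoate.

Step 9
Reactants: 13 (S)-3,5,5-trimethyl-4-vinylcyclohex-3-en-1-yl 4-(tert-butyldimethylsilyloxy)but-2-ynoate
Product: 14 (2R,10R)-17-(tert-butyldimethylsilyloxy)-12,13,14,15,16-pentanorlabda-5,8-dien-11,2-olide (bridged lactone; C5=C6 and C8=C9 in ring B)
Conditions: PhMe (0.01 M), BHT (cat.), 180 °C, sealed vessel
Reagents that add atoms: none
Why: Thermal, concerted [4+2] cycloaddition (intramolecular Diels–Alder reaction) of the s-cis C10=C5–C6=C7 diene with the ynoate held on O2, without ionic or radical intermediates; the closest known reaction types are ester-tethered intramolecular Diels–Alder reactions of alkynoates and the bimolecular additions of acetylenic esters to 2,6,6-trimethyl-1-vinylcyclohexene. Ring B is closed by the cycloaddition itself (C9–C10 and C7–C8 formed together, giving the C5=C6/C8=C9 1,4-cyclohexadiene), and the six-membered lactone (C1, C2, O, C11, C9, C10) is closed by the same C9–C10 bond because the four tether atoms C1, C2, O and C11 already join C10 to C9; it bridges ring A as a 2-oxabicyclo[3.3.1]nonane. The only new stereocentre, C10, is controlled by the C2 carbinol: with the ester oxygen axial on the ring A half-chair the alkyne reaches C10 only on the face cis to O2, so C9 ends cis to O2 and C20 trans (10R). Regioselectivity (C9 with C11 to the fully substituted C10, C8 with C17 to C7) is imposed by the tether and agrees with the electronic bias of the diene; an alkyne has no endo/exo issue and is slim enough for the tetrasubstituted terminus. The step needs chemoselectivity against bimolecular addition and against 1,5-hydrogen shift in the diene, which high dilution, a radical inhibitor and the lowest workable temperature are meant to secure.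

Step 10
Reactants: 14 (2R,10R)-17-(tert-butyldimethylsilyloxy)-12,13,14,15,16-pentanorlabda-5,8-dien-11,2-olide
Product: 15 (2R,10R)-17-(tert-butyldimethylsilyloxy)-12,13,14,15,16-pentanorlabda-5,8-diene-2,11-diol
Conditions: i-Bu2AlH, CH2Cl2, −78 to 0 °C; aq. potassium sodium tartrate
Reagents that add atoms: none
Why: 1,2-Reduction of an α,β-unsaturated lactone to the allylic alcohol with release of the C2 hydroxyl; relief of the 1,3-diaxial strain of the bridged ring favours opening, and the silyl ether on O17 is inert.

Step 11
Reactants: 15 (2R,10R)-17-(tert-butyldimethylsilyloxy)-12,13,14,15,16-pentanorlabda-5,8-diene-2,11-diol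
Product: 16 (2R,5R,10R)-17-(tert-butyldimethylsilyloxy)-12,13,14,15,16-pentanorlabd-8-ene-2,11-diol
Conditions: H2 (1 atm), 10% Pd/C, EtOAc, Et3N (trace), rt
Reagents that add atoms: none
Why: Heterogeneous hydrogenation in which only the trisubstituted C5=C6 binds to the metal, the tetrasubstituted C8=C9 being inert; with the lactone open, C20 and one C4 methyl are axial on the same face of ring A, so hydrogen adds to C5 from the opposite face and gives the trans fusion (5R), the facial course known for bimolecular adducts of this diene type with acetylenic esters. The amine is added to suppress allylic C–O hydrogenolysis.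

Step 12
Reactants: 16 (2R,5R,10R)-17-(tert-butyldimethylsilyloxy)-12,13,14,15,16-pentanorlabd-8-ene-2,11-diol
Product: 17 (2R,5R,10R)-17-(tert-butyldimethylsilyloxy)-2-hydroxy-12,13,14,15,16-pentanorlabd-8-en-11-al
Conditions: MnO2 (activated, excess), CH2Cl2, rt
Reagents that add atoms: none
Why: MnO2 oxidises the primary allylic alcohol selectively and leaves the saturated secondary alcohol at C2.

Step 13
Reactants: 17 (2R,5R,10R)-17-(tert-butyldimethylsilyloxy)-2-hydroxy-12,13,14,15,16-pentanorlabd-8-en-11-al
Product: 18 (2R,5R,10R)-17-(tert-butyldimethylsilyloxy)-13,14,15,16-tetranorlabda-8,11-dien-2-ol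
Conditions: Ph3PCH3Br, KOt-Bu (3 equiv each), THF, 0 °C to rt
Reagents that add atoms: methyltriphenylphosphonium bromide, C[P+](c1ccccc1)(c1ccccc1)c1ccccc1.[Br-]
Why: Wittig methylenation of a hindered enal without α-hydrogen, the same situation as in 2,6,6-trimethylcyclohex-1-enecarbaldehyde; excess ylide covers the free hydroxyl.

Step 14
Reactants: 12 4-(tert-butyldimethylsilyloxy)but-2-ynoic acid
Product: 19 2-(trimethylsilyl)ethyl 4-(tert-butyldimethylsilyloxy)but-2-ynoate
Conditions: Me3SiCH2CH2OH, DCC, DMAP (cat.), CH2Cl2, 0 °C
Reagents that add atoms: 2-(trimethylsilyl)ethanol, C[Si](C)(C)CCO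
Why: Steglich esterification; the silylethyl ester is chosen because fluoride can remove it at the end without touching an acetate.

Step 15
Reactants: 19 2-(trimethylsilyl)ethyl 4-(tert-butyldimethylsilyloxy)but-2-ynoate
Product: 21 2-(trimethylsilyl)ethyl 4-acetoxybut-2-ynoate, via hydroxy ynoate 20 (not isolated)
Conditions: HF·pyridine, pyridine, THF, 0 °C to rt; then Ac2O, DMAP, rt
Reagents that add atoms: acetic anhydride, CC(=O)OC(C)=O
Why: HF·pyridine cleaves the primary silyl ether but leaves the 2-(trimethylsilyl)ethyl ester, and the liberated alcohol is acetylated in the same flask.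

Step 16
Reactants: 21 2-(trimethylsilyl)ethyl 4-acetoxybut-2-ynoate
Product: 22 2-(trimethylsilyl)ethyl (Z)-4-acetoxy-3-iodobut-2-enoate
Conditions: NaI, AcOH, 70 °C
Reagents that add atoms: sodium iodide, [Na+].[I-]
Why: Conjugate hydroiodination of an ynoate; iodide adds at C3 and the allenolate is protonated anti, so iodine ends cis to the ester (Z), and moderate temperature avoids equilibration to the E isomer.

Step 17
Reactants: 18 (2R,5R,10R)-17-(tert-butyldimethylsilyloxy)-13,14,15,16-tetranorlabda-8,11-dien-2-ol; 22 2-(trimethylsilyl)ethyl (Z)-4-acetoxy-3-iodobut-2-enoate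
Product: 24 2-(trimethylsilyl)ethyl (2R,5R,10R,13E)-16-acetoxy-17-(tert-butyldimethylsilyloxy)-2-hydroxylabda-8,13-dien-15-oate, via B-alkyl-9-BBN 23 (not isolated)
Conditions: 9-BBN (2.5 equiv), THF, 0 to 40 °C; then 22, Pd(dppf)Cl2 (cat.), AsPh3, Cs2CO3, DMF/H2O, rt
Reagents that add atoms: none
Why: Anti-Markovnikov hydroboration of the vinyl group (the tetrasubstituted C8=C9 does not react; excess borane allows for the free hydroxyl), then B-alkyl Suzuki–Miyaura coupling with retention of the iodoalkene geometry, so C12 ends cis to the ester, which is the 13E arrangement.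

Step 18
Reactants: 24 2-(trimethylsilyl)ethyl (2R,5R,10R,13E)-16-acetoxy-17-(tert-butyldimethylsilyloxy)-2-hydroxylabda-8,13-dien-15-oate
Product: 25 2-(trimethylsilyl)ethyl (2R,5R,10R,13E)-16-acetoxy-2,17-dihydroxylabda-8,13-dien-15-oate
Conditions: HF·pyridine, pyridine, THF, 0 °C to rt
Reagents that add atoms: none
Why: Buffered HF·pyridine removes the primary allylic silyl ether and leaves the silylethyl ester and the acetate.

Step 19
Reactants: 25 2-(trimethylsilyl)ethyl (2R,5R,10R,13E)-16-acetoxy-2,17-dihydroxylabda-8,13-dien-15-oate
Product: 28 2-(trimethylsilyl)ethyl (2R,5R,9R,10R,13E)-16-acetoxy-2-hydroxylabda-8(17),13-dien-15-oate, via sulfonylhydrazine adduct 26 (not isolated), via allylic diazene 27 (not isolated)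
Conditions: 2-nitrobenzenesulfonylhydrazide, PPh3, DEAD, THF, −30 °C; then rt
Reagents that add atoms: none
Why: Mitsunobu displacement of the primary allylic alcohol by the sulfonylhydrazide, loss of sulfinate to the monoalkyl diazene and retro-ene loss of N2, which passes hydrogen suprafacially to C9 as C8=C17 forms; axial delivery on the face away from the C20 methyl gives 9R with the side chain equatorial. The C2 hydroxyl is spared because substitution there would require approach between the two axial methyl groups.

Step 20
Reactants: 28 2-(trimethylsilyl)ethyl (2R,5R,9R,10R,13E)-16-acetoxy-2-hydroxylabda-8(17),13-dien-15-oate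
Product: 29 (2R,5R,9R,10R,13E)-16-acetoxy-2-hydroxylabda-8(17),13-dien-15-oic acid (CNP0292310.2)
Conditions: TASF [(Me2N)3S+ Me3SiF2−], DMF, 0 °C to rt; then dilute HCl to pH 3
Reagents that add atoms: none
Why: Fluoride-induced fragmentation of the 2-(trimethylsilyl)ethyl ester to the carboxylate, ethene and Me3SiF under non-hydrolytic conditions, which should leave the allylic acetate, both alkenes and the free alcohol untouched.

## Compound list

1 | ketoisophorone (2,6,6-trimethylcyclohex-2-ene-1,4-dione) | CC1=CC(=O)CC(C)(C)C1=O | starting material
2 | (R)-4-hydroxy-2,6,6-trimethylcyclohex-2-en-1-one | CC1=C[C@H](O)CC(C)(C)C1=O | intermediate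
3 | (R)-4-(tert-butyldimethylsilyloxy)-2,6,6-trimethylcyclohex-2-en-1-one | CC1=C[C@H](O[Si](C)(C)C(C)(C)C)CC(C)(C)C1=O | intermediate
4 | lithium (S)-4-(tert-butyldimethylsilyloxy)-2,6,6-trimethylcyclohex-1-en-1-olate (formed in the flask) | [Li+].CC1=C([O-])C(C)(C)C[C@@H](O[Si](C)(C)C(C)(C)C)C1 | intermediate
5 | (S)-4-(tert-butyldimethylsilyloxy)-2,6,6-trimethylcyclohex-1-en-1-yl trifluoromethanesulfonate | CC1=C(OS(=O)(=O)C(F)(F)F)C(C)(C)C[C@@H](O[Si](C)(C)C(C)(C)C)C1 | intermediate
6 | tributyl(vinyl)stannane | C=C[Sn](CCCC)(CCCC)CCCC | starting material
7 | (S)-tert-butyldimethyl[(3,5,5-trimethyl-4-vinylcyclohex-3-en-1-yl)oxy]silane | C=CC1=C(C)C[C@H](O[Si](C)(C)C(C)(C)C)CC1(C)C | intermediate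
8 | (S)-3,5,5-trimethyl-4-vinylcyclohex-3-en-1-ol | C=CC1=C(C)C[C@H](O)CC1(C)C | intermediate
9 | propargyl alcohol | C#CCO | starting material
10 | tert-butyldimethyl(prop-2-yn-1-yloxy)silane | C#CCO[Si](C)(C)C(C)(C)C | intermediate
11 | [3-(tert-butyldimethylsilyloxy)prop-1-yn-1-yl]lithium (formed in the flask) | [Li]C#CCO[Si](C)(C)C(C)(C)C | intermediate
12 | 4-(tert-butyldimethylsilyloxy)but-2-ynoic acid | OC(=O)C#CCO[Si](C)(C)C(C)(C)C | intermediate
13 | (S)-3,5,5-trimethyl-4-vinylcyclohex-3-en-1-yl 4-(tert-butyldimethylsilyloxy)but-2-ynoate | C=CC1=C(C)C[C@H](OC(=O)C#CCO[Si](C)(C)C(C)(C)C)CC1(C)C | intermediate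
14 | (2R,10R)-17-(tert-butyldimethylsilyloxy)-12,13,14,15,16-pentanorlabda-5,8-dien-11,2-olide (bridged lactone) | O=C1O[C@@H]2CC(C)(C)C3=CCC(CO[Si](C)(C)C(C)(C)C)=C1[C@]3(C)C2 | intermediate
15 | (2R,10R)-17-(tert-butyldimethylsilyloxy)-12,13,14,15,16-pentanorlabda-5,8-diene-2,11-diol | OCC1=C(CO[Si](C)(C)C(C)(C)C)CC=C2C(C)(C)C[C@@H](O)C[C@@]12C | intermediate
16 | (2R,5R,10R)-17-(tert-butyldimethylsilyloxy)-12,13,14,15,16-pentanorlabd-8-ene-2,11-diol | OCC1=C(CO[Si](C)(C)C(C)(C)C)CC[C@@H]2C(C)(C)C[C@@H](O)C[C@@]12C | intermediate
17 | (2R,5R,10R)-17-(tert-butyldimethylsilyloxy)-2-hydroxy-12,13,14,15,16-pentanorlabd-8-en-11-al | O=CC1=C(CO[Si](C)(C)C(C)(C)C)CC[C@@H]2C(C)(C)C[C@@H](O)C[C@@]12C | intermediate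
18 | (2R,5R,10R)-17-(tert-butyldimethylsilyloxy)-13,14,15,16-tetranorlabda-8,11-dien-2-ol | C=CC1=C(CO[Si](C)(C)C(C)(C)C)CC[C@@H]2C(C)(C)C[C@@H](O)C[C@@]12C | intermediate
19 | 2-(trimethylsilyl)ethyl 4-(tert-butyldimethylsilyloxy)but-2-ynoate | C[Si](C)(C)CCOC(=O)C#CCO[Si](C)(C)C(C)(C)C | intermediate
20 | 2-(trimethylsilyl)ethyl 4-hydroxybut-2-ynoate (formed in the flask) | C[Si](C)(C)CCOC(=O)C#CCO | intermediate
21 | 2-(trimethylsilyl)ethyl 4-acetoxybut-2-ynoate | CC(=O)OCC#CC(=O)OCC[Si](C)(C)C | intermediate
22 | 2-(trimethylsilyl)ethyl (Z)-4-acetoxy-3-iodobut-2-enoate | CC(=O)OC/C(I)=C/C(=O)OCC[Si](C)(C)C | intermediate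
23 | (2R,5R,10R)-12-(9-borabicyclo[3.3.1]nonan-9-yl)-17-(tert-butyldimethylsilyloxy)-13,14,15,16-tetranorlabd-8-en-2-ol (formed in the flask) | C(CC1=C(CO[Si](C)(C)C(C)(C)C)CC[C@@H]2C(C)(C)C[C@@H](O)C[C@@]12C)B3C4CCCC3CCC4 | intermediate
24 | 2-(trimethylsilyl)ethyl (2R,5R,10R,13E)-16-acetoxy-17-(tert-butyldimethylsilyloxy)-2-hydroxylabda-8,13-dien-15-oate | CC(=O)OC/C(CCC1=C(CO[Si](C)(C)C(C)(C)C)CC[C@@H]2C(C)(C)C[C@@H](O)C[C@@]12C)=C/C(=O)OCC[Si](C)(C)C | intermediate
25 | 2-(trimethylsilyl)ethyl (2R,5R,10R,13E)-16-acetoxy-2,17-dihydroxylabda-8,13-dien-15-oate | CC(=O)OC/C(CCC1=C(CO)CC[C@@H]2C(C)(C)C[C@@H](O)C[C@@]12C)=C/C(=O)OCC[Si](C)(C)C | intermediate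
26 | 2-(trimethylsilyl)ethyl (2R,5R,10R,13E)-16-acetoxy-2-hydroxy-17-[1-(2-nitrobenzenesulfonyl)hydrazin-1-yl]labda-8,13-dien-15-oate (formed in the flask) | CC(=O)OC/C(CCC1=C(CN(N)S(=O)(=O)c3ccccc3[N+](=O)[O-])CC[C@@H]2C(C)(C)C[C@@H](O)C[C@@]12C)=C/C(=O)OCC[Si](C)(C)C | intermediate
27 | 2-(trimethylsilyl)ethyl (2R,5R,10R,13E)-16-acetoxy-17-diazenyl-2-hydroxylabda-8,13-dien-15-oate (formed in the flask) | CC(=O)OC/C(CCC1=C(CN=N)CC[C@@H]2C(C)(C)C[C@@H](O)C[C@@]12C)=C/C(=O)OCC[Si](C)(C)C | intermediate
28 | 2-(trimethylsilyl)ethyl (2R,5R,9R,10R,13E)-16-acetoxy-2-hydroxylabda-8(17),13-dien-15-oate | C=C1CC[C@@H]2C(C)(C)C[C@@H](O)C[C@@]2(C)[C@@H]1CC/C(=C\C(=O)OCC[Si](C)(C)C)COC(C)=O | intermediate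
29 | (2R,5R,9R,10R,13E)-16-acetoxy-2-hydroxylabda-8(17),13-dien-15-oic acid (CNP0292310.2) | C=C1CC[C@@H]2C(C)(C)C[C@@H](O)C[C@@]2(C)[C@@H]1CC/C(=C\C(=O)O)COC(C)=O | target

## Step count and risks

Total step count: 20. Longest linear sequence: 15 steps (1 to 29 through steps 1–5, 8–13 and 17–20).

Least certain steps:

Step 9 (key step). The most likely failure is a cycloaddition that is too slow at temperatures the diene tolerates. The ester must adopt its less stable conformation about the acyl–oxygen bond and C10 is fully substituted, so 1,5-hydrogen shift in the diene and bimolecular addition may take over. The fallback uses a doubly activated dienophile. Setting out from 8, esterification with methyl hydrogen but-2-ynedioate (DCC, cat. DMAP) would give the mixed diester (S)-3,5,5-trimethyl-4-vinylcyclohex-3-en-1-yl methyl but-2-ynedioate F1. Its cycloaddition should proceed near 110 °C, by analogy with the bimolecular additions of but-2-ynedioates to this diene type, to the bridged lactone ester methyl (2R,10R)-12,13,14,15,16-pentanorlabda-5,8-dien-11,2-olid-17-oate F2. i-Bu2AlH would reduce both carboxyl groups to (2R,10R)-12,13,14,15,16-pentanorlabda-5,8-diene-2,11,17-triol F3, and silylation with one equivalent of TBSCl at the less hindered O17 (O11 is next to the quaternary C10, O2 is secondary) would come back to the route at 15.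

Step 11. The most likely failure is hydrogenolysis of an allylic C–O bond, or migration of C5=C6 into conjugation before reduction, because palladium can form allyl species from a skipped diene carrying two allylic oxygens; sluggish uptake at the hindered alkene is the other possibility. The fallback reduces the alkene while C8=C9 is an enoate, as in the bimolecular adducts. Setting out from 14, K2CO3 in MeOH would open the lactone to methyl (2R,10R)-17-(tert-butyldimethylsilyloxy)-2-hydroxy-12,13,14,15,16-pentanorlabda-5,8-dien-11-oate F4. Hydrogenation over Pd/C would give methyl (2R,5R,10R)-17-(tert-butyldimethylsilyloxy)-2-hydroxy-12,13,14,15,16-pentanorlabd-8-en-11-oate F5, and i-Bu2AlH would return to the route at 16.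

Step 19. The most likely failure is a stalled Mitsunobu displacement at the crowded allylic carbon, or incomplete facial selectivity in the hydrogen transfer to C9, since the control is steric and stereoelectronic only. The fallback reaches the same diazene without a substitution step. Setting out from 25, MnO2 would give the enal 2-(trimethylsilyl)ethyl (2R,5R,10R,13E)-16-acetoxy-2-hydroxy-17-oxolabda-8,13-dien-15-oate F6. Condensation with p-toluenesulfonylhydrazide would give its tosylhydrazone F7, and 1,2-reduction with catecholborane followed by NaOAc·3H2O and warming would eliminate sulfinate and N2 with alkene transposition, returning to the route at 28. This fallback answers the displacement problem; it would not change the facial course.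

Step 17. The most likely failure is slow transmetalation of the β-branched alkylborane, which would leave room for protodeboronation, for cleavage of the acetate by aqueous carbonate, or for ionisation of the allylic acetate by zerovalent palladium. The fallback is a base-free alkylzinc coupling. Setting out from 18, hydroboration with 9-BBN and oxidation (NaOH, H2O2) would give (2R,5R,10R)-17-(tert-butyldimethylsilyloxy)-13,14,15,16-tetranorlabd-8-ene-2,12-diol F8. I2, PPh3 and imidazole would convert the primary alcohol to (2R,5R,10R)-17-(tert-butyldimethylsilyloxy)-12-iodo-13,14,15,16-tetranorlabd-8-en-2-ol F9 (the hindered C2 hydroxyl should not react). Zinc insertion (Zn, LiCl, THF; transient O-silylation with Me3SiCl if needed) would give the alkylzinc iodide F10, and Negishi coupling with 22 under Pd(PPh3)4 would return to the route at 24.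

Step 3. The most likely failure is competing 1,2-reduction of the carbonyl or incomplete O-triflation of the hindered, boron-associated enolate. The fallback separates the two events. Setting out from 3, hydrogenation over Pd/C in EtOAc would give (4S)-4-(tert-butyldimethylsilyloxy)-2,2,6-trimethylcyclohexan-1-one F11 (C6 epimers, which converge), and KN(SiMe3)2 with PhNTf2 at −78 °C, where only the methine side can enolise, would return to the route at 5.

## Further compounds

F1 | step 9 | (S)-3,5,5-trimethyl-4-vinylcyclohex-3-en-1-yl methyl but-2-ynedioate | C=CC1=C(C)C[C@H](OC(=O)C#CC(=O)OC)CC1(C)C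
F2 | step 9 | methyl (2R,10R)-12,13,14,15,16-pentanorlabda-5,8-dien-11,2-olid-17-oate | O=C1O[C@@H]2CC(C)(C)C3=CCC(C(=O)OC)=C1[C@]3(C)C2
F3 | step 9 | (2R,10R)-12,13,14,15,16-pentanorlabda-5,8-diene-2,11,17-triol | OCC1=C(CO)CC=C2C(C)(C)C[C@@H](O)C[C@@]12C
F4 | step 11 | methyl (2R,10R)-17-(tert-butyldimethylsilyloxy)-2-hydroxy-12,13,14,15,16-pentanorlabda-5,8-dien-11-oate | COC(=O)C1=C(CO[Si](C)(C)C(C)(C)C)CC=C2C(C)(C)C[C@@H](O)C[C@@]12C
F5 | step 11 | methyl (2R,5R,10R)-17-(tert-butyldimethylsilyloxy)-2-hydroxy-12,13,14,15,16-pentanorlabd-8-en-11-oate | COC(=O)C1=C(CO[Si](C)(C)C(C)(C)C)CC[C@@H]2C(C)(C)C[C@@H](O)C[C@@]12C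
F6 | step 19 | 2-(trimethylsilyl)ethyl (2R,5R,10R,13E)-16-acetoxy-2-hydroxy-17-oxolabda-8,13-dien-15-oate | CC(=O)OC/C(CCC1=C(C=O)CC[C@@H]2C(C)(C)C[C@@H](O)C[C@@]12C)=C/C(=O)OCC[Si](C)(C)C
F7 | step 19 | p-toluenesulfonylhydrazone of F6 at C17 | CC(=O)OC/C(CCC1=C(C=NNS(=O)(=O)c3ccc(C)cc3)CC[C@@H]2C(C)(C)C[C@@H](O)C[C@@]12C)=C/C(=O)OCC[Si](C)(C)C
F8 | step 17 | (2R,5R,10R)-17-(tert-butyldimethylsilyloxy)-13,14,15,16-tetranorlabd-8-ene-2,12-diol | OCCC1=C(CO[Si](C)(C)C(C)(C)C)CC[C@@H]2C(C)(C)C[C@@H](O)C[C@@]12C
F9 | step 17 | (2R,5R,10R)-17-(tert-butyldimethylsilyloxy)-12-iodo-13,14,15,16-tetranorlabd-8-en-2-ol | ICCC1=C(CO[Si](C)(C)C(C)(C)C)CC[C@@H]2C(C)(C)C[C@@H](O)C[C@@]12C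
F10 | step 17 | alkylzinc iodide from F9 (zinc on C12) | I[Zn]CCC1=C(CO[Si](C)(C)C(C)(C)C)CC[C@@H]2C(C)(C)C[C@@H](O)C[C@@]12C
F11 | step 3 | (4S)-4-(tert-butyldimethylsilyloxy)-2,2,6-trimethylcyclohexan-1-one (C6 epimers) | CC1C[C@H](O[Si](C)(C)C(C)(C)C)CC(C)(C)C1=O
A1 | alternative 1 | (1S,5S)-verbenone | CC1=CC(=O)[C@H]2C[C@@H]1C2(C)C
A2 | alternative 1 | methyl (4-allyl-4,6,6-trimethyl-2-oxobicyclo[3.1.1]hept-3-yl)acetate, allyl anti to the gem-dimethyl bridge, C9 epimers | C=CC[C@@]1(C)C(CC(=O)OC)C(=O)[C@H]2C[C@@H]1C2(C)C
A3 | alternative 1 | methyl 2-formyloxy-8-oxo-13,14,15,16,17-pentanorlabdan-12-oate with the C2, C5, C9 and C10 configurations of 29 | O=C1CC[C@@H]2C(C)(C)C[C@@H](OC=O)C[C@@]2(C)[C@@H]1CC(=O)OC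
A4 | alternative 2 | (R)-α-ionone | CC(=O)/C=C/[C@H]1C(C)=CCCC1(C)C
A5 | alternative 2 | ring A alkenyl triflate: C10 bears C20 and (E)-CH=CH–CO2Me, C5 bears CH2CH2C(OTf)=CH2, O2 as TBS ether; C2, C5 and C10 as in 29 | C=C(OS(=O)(=O)C(F)(F)F)CC[C@@H]1C(C)(C)C[C@@H](O[Si](C)(C)C(C)(C)C)C[C@@]1(C)/C=C/C(=O)OC
A6 | alternative 2 | methyl 2-(tert-butyldimethylsilyloxy)-13,14,15,16-tetranorlabd-8(17)-en-12-oate with the ring configurations of 29 | C=C1CC[C@@H]2C(C)(C)C[C@@H](O[Si](C)(C)C(C)(C)C)C[C@@]2(C)[C@@H]1CC(=O)OC
A7 | alternative 3 | acyclic triene: C4=C18 initiator, (E)-C5=C10, (Z)-C8=C9 allylsilane with CH2SiMe3 as C17, (2R)-silyloxy group, C12 pivalate | C=C(C)C[C@@H](O[Si](C)(C)C(C)(C)C)C/C(C)=C/CC/C(C[Si](C)(C)C)=C/CCOC(=O)C(C)(C)C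
A8 | alternative 3 | 2-(tert-butyldimethylsilyloxy)-13,14,15,16-tetranorlabd-8(17)-en-12-yl pivalate with the ring configurations of 29 | C=C1CC[C@@H]2C(C)(C)C[C@@H](O[Si](C)(C)C(C)(C)C)C[C@@]2(C)[C@@H]1CCOC(=O)C(C)(C)C
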